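**Retrosynthetic overview**

1. Target 27 comes from dienol 25 by acetylation of the C18 hydroxyl and removal of all silyl groups. The chain is numbered from the CH2OH carbon C1 to C15, and C18 is the oxygenated carbon on C7.
2. The strategy rests on the C6=C7 alkene: C7 carries C18 (CH2–O) and C8, and C6 carries H and C5 cis to C18. This is the pattern left by prop-2-yn-1-ol after anti addition of C8 to C7 and C5 to C6, so C7–C8 and C5–C6 are cut together into Grignard 14 (C8–C15), the alkoxide of 22 (C6, C7, C18) and iodide 21 (C1–C5).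
3. Grignard 14 comes from (R)-linalool: Shi epoxidation and 5-exo cyclisation build the oxolane ring (O, C11–C14), ozonolysis gives the C10 aldehyde, asymmetric allylboration sets C10, then ozonolysis–reduction, bromination and magnesium insertion.
4. Iodide 21 comes from silyl-protected but-3-yn-1-ol by zirconium-catalysed methylalumination with formaldehyde capture (2E alkene), silyl exchange and iodination.
5. Ring order: the oxolane is the only ring and is closed in step 2; the key step closes no ring.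

Key step: step 14

Remark: (R)-(−)-linalool of high enantiomeric purity and the tert-butyldimethylsilyl ether of but-3-yn-1-ol are taken as commercial; the latter is otherwise one silylation from but-3-yn-1-ol.

**Route**

Step 1
Reactants: 1 (R)-linalool
Product: 2 (3R)-5-[(2R)-3,3-dimethyloxiran-2-yl]-3-methylpent-1-en-3-ol
Conditions: D-fructose-derived Shi ketone (1,2:4,5-di-O-isopropylidene-β-D-erythro-2,3-hexodiulo-2,6-pyranose, 30 mol %), KHSO5 (as 2KHSO5·KHSO4·K2SO4), K2CO3, Bu4NHSO4 (cat.), Na2B4O7 buffer, MeCN/CH2(OMe)2/H2O, 0 °C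
Reagents that add atoms: potassium peroxymonosulfate, [K+].[O-]S(=O)(=O)OO
Why: Shi asymmetric epoxidation, in which the chiral dioxirane attacks the electron-rich trisubstituted alkene through a spiro transition state under reagent control and should give the 6R epoxide, while the monosubstituted vinyl group is too unreactive to compete.

Step 2
Reactants: 2 (3R)-5-[(2R)-3,3-dimethyloxiran-2-yl]-3-methylpent-1-en-3-ol
Product: 3 2-[(2S,5R)-5-ethenyl-5-methyloxolan-2-yl]propan-2-ol (cis-furanoid linalool oxide)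
Conditions: CSA (10 mol %), CH2Cl2, 0 °C
Reagents that add atoms: none
Why: Acid-catalysed intramolecular epoxide opening (5-exo-tet) by the tertiary hydroxyl at the secondary epoxide carbon with inversion, so the R epoxide carbon becomes the S ring carbon (C14 of the target) cis to the vinyl group; the 6-endo pyran isomer is the expected minor product and should be removable by chromatography.

Step 3
Reactants: 3 2-[(2S,5R)-5-ethenyl-5-methyloxolan-2-yl]propan-2-ol
Product: 4 triethyl-[2-[(2S,5R)-5-ethenyl-5-methyloxolan-2-yl]propan-2-yloxy]silane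
Conditions: TESOTf, 2,6-lutidine, CH2Cl2, −78 to 0 °C
Reagents that add atoms: triethylsilyl trifluoromethanesulfonate, CC[Si](CC)(CC)OS(=O)(=O)C(F)(F)F
Why: Silylation with a silyl triflate and a hindered base caps the tertiary carbinol, which could otherwise close onto the cis aldehyde of step 4 as a bicyclic lactol and would later quench the Grignard reagent.

Step 4
Reactants: 4 triethyl-[2-[(2S,5R)-5-ethenyl-5-methyloxolan-2-yl]propan-2-yloxy]silane
Product: 6 (2R,5S)-2-methyl-5-(2-triethylsilyloxypropan-2-yl)oxolane-2-carbaldehyde, via ozonide 5 (not isolated)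
Conditions: O3, CH2Cl2, −78 °C; then PPh3, −78 °C to rt
Reagents that add atoms: ozone, [O-][O+]=O
Why: Ozonolysis with reductive work-up (Criegee mechanism) cleaves the only alkene, and the alpha carbon is quaternary, so the aldehyde cannot epimerise.

Step 5
Reactants: 6 (2R,5S)-2-methyl-5-(2-triethylsilyloxypropan-2-yl)oxolane-2-carbaldehyde
Product: 8 (1S)-1-[(2R,5S)-2-methyl-5-(2-triethylsilyloxypropan-2-yl)oxolan-2-yl]but-3-en-1-ol, via borinate 7 (not isolated)
Conditions: (−)-Ipc2BOMe, allylMgBr, Et2O, 0 °C to rt; then 6, Et2O, −78 °C; then NaOH, H2O2, 0 °C to rt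
Reagents that add atoms: (−)-B-allyldiisopinocampheylborane, C=CCB([C@@H]1C[C@@H]2C[C@@H](C2(C)C)[C@H]1C)[C@@H]1C[C@@H]2C[C@@H](C2(C)C)[C@H]1C, formed in the flask from allylmagnesium bromide, C=CC[Mg]Br
Why: Brown asymmetric allylboration through a closed chair (Zimmerman–Traxler) transition state under reagent control, the reagent derived from (+)-α-pinene adding to the Si face of the aldehyde to set C10 as S; the quaternary alpha carbon differentiates only methyl from ring CH2, so substrate bias should be small.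

Step 6
Reactants: 8 (1S)-1-[(2R,5S)-2-methyl-5-(2-triethylsilyloxypropan-2-yl)oxolan-2-yl]but-3-en-1-ol
Product: 9 triethyl-[(1S)-1-[(2R,5S)-2-methyl-5-(2-triethylsilyloxypropan-2-yl)oxolan-2-yl]but-3-enoxy]silane
Conditions: TESOTf, 2,6-lutidine, CH2Cl2, −78 to 0 °C
Reagents that add atoms: triethylsilyl trifluoromethanesulfonate, CC[Si](CC)(CC)OS(=O)(=O)C(F)(F)F
Why: Silyl triflate silylation is forceful enough for the hindered secondary hydroxyl next to the quaternary carbon and gives a protecting group that leaves in the same final operation as the others.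

Step 7
Reactants: 9 triethyl-[(1S)-1-[(2R,5S)-2-methyl-5-(2-triethylsilyloxypropan-2-yl)oxolan-2-yl]but-3-enoxy]silane
Product: 12 (3S)-3-triethylsilyloxy-3-[(2R,5S)-2-methyl-5-(2-triethylsilyloxypropan-2-yl)oxolan-2-yl]propan-1-ol, via ozonide 10 (not isolated), via aldehyde 11 (not isolated)
Conditions: O3, CH2Cl2, −78 °C; then NaBH4, MeOH, −78 to 0 °C
Reagents that add atoms: ozone, [O-][O+]=O
Why: Ozonolysis followed by hydride reduction in the same flask removes the terminal carbon and gives the C8 primary alcohol, the beta-silyloxy aldehyde being reduced before it can eliminate.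

Step 8
Reactants: 12 (3S)-3-triethylsilyloxy-3-[(2R,5S)-2-methyl-5-(2-triethylsilyloxypropan-2-yl)oxolan-2-yl]propan-1-ol
Product: 13 [(1S)-3-bromo-1-[(2R,5S)-2-methyl-5-(2-triethylsilyloxypropan-2-yl)oxolan-2-yl]propoxy]triethylsilane
Conditions: CBr4, PPh3, imidazole, CH2Cl2, 0 °C
Reagents that add atoms: carbon tetrabromide, BrC(Br)(Br)Br
Why: Appel reaction, an SN2 displacement of the alkoxyphosphonium ion at the unhindered primary carbon, with imidazole keeping the medium non-acidic for the silyl ethers.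

Step 9
Reactants: 13 [(1S)-3-bromo-1-[(2R,5S)-2-methyl-5-(2-triethylsilyloxypropan-2-yl)oxolan-2-yl]propoxy]triethylsilane
Product: 14 [(3S)-3-triethylsilyloxy-3-[(2R,5S)-2-methyl-5-(2-triethylsilyloxypropan-2-yl)oxolan-2-yl]propyl]magnesium bromide (fragment 2; titrated THF solution)
Conditions: Mg turnings (activated with a crystal of I2), THF, rt to 40 °C
Reagents that add atoms: magnesium, [Mg]
Why: Magnesium insertion into a primary alkyl bromide; the silyl ether sits gamma to the carbon–magnesium bond, so beta-elimination is not possible, and 3-silyloxyalkyl Grignard reagents are stable in ether solvents.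

Step 10
Reactants: 15 tert-butyl(but-3-ynoxy)dimethylsilane
Product: 18 (2E)-5-(tert-butyldimethylsilyloxy)-3-methylpent-2-en-1-ol, via alkenylalane 16 (not isolated), via lithium alanate 17 (not isolated)
Conditions: AlMe3 (2.5 equiv), Cp2ZrCl2 (20 mol %), CH2Cl2, 0 °C to rt; volatiles removed; n-BuLi, THF/hexane, −78 °C; (CH2O)n, −78 °C to rt; H2O
Reagents that add atoms: trimethylaluminium, C[Al](C)C; formaldehyde (from paraformaldehyde), C=O
Why: Negishi zirconium-catalysed methylalumination adds methyl and aluminium syn across the terminal alkyne with aluminium on the terminal carbon, and the derived alanate captures formaldehyde with retention, which fixes the 2E geometry.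

Step 11
Reactants: 18 (2E)-5-(tert-butyldimethylsilyloxy)-3-methylpent-2-en-1-ol
Product: 19 tert-butyl-[(3E)-5-(tert-butyldiphenylsilyloxy)-3-methylpent-3-enoxy]dimethylsilane
Conditions: TBDPSCl, imidazole, CH2Cl2, rt
Reagents that add atoms: tert-butylchlorodiphenylsilane, CC(C)(C)[Si](Cl)(c1ccccc1)c1ccccc1
Why: Standard silylation of a primary allylic alcohol with a group that survives the acidic cleavage of the other silyl ether in step 12.

Step 12
Reactants: 19 tert-butyl-[(3E)-5-(tert-butyldiphenylsilyloxy)-3-methylpent-3-enoxy]dimethylsilane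
Product: 20 (3E)-5-(tert-butyldiphenylsilyloxy)-3-methylpent-3-en-1-ol
Conditions: CSA (10 mol %), MeOH/CH2Cl2, 0 °C
Reagents that add atoms: none
Why: Selective acid-catalysed methanolysis, the primary tert-butyldimethylsilyl ether being cleaved much faster than the bulkier tert-butyldiphenylsilyl ether.

Step 13
Reactants: 20 (3E)-5-(tert-butyldiphenylsilyloxy)-3-methylpent-3-en-1-ol
Product: 21 tert-butyl-[(2E)-5-iodo-3-methylpent-2-enoxy]diphenylsilane (fragment 3)
Conditions: I2, PPh3, imidazole, CH2Cl2, 0 °C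
Reagents that add atoms: iodine, II
Why: Appel-type iodination by SN2 displacement at the primary homoallylic carbon, which cannot undergo allylic transposition.

Step 14
Reactants: 22 prop-2-yn-1-ol; 14 [(3S)-3-triethylsilyloxy-3-[(2R,5S)-2-methyl-5-(2-triethylsilyloxypropan-2-yl)oxolan-2-yl]propyl]magnesium bromide; 21 tert-butyl-[(2E)-5-iodo-3-methylpent-2-enoxy]diphenylsilane
Product: 25 (2Z,6E)-8-(tert-butyldiphenylsilyloxy)-6-methyl-2-[(3S)-3-triethylsilyloxy-3-[(2R,5S)-2-methyl-5-(2-triethylsilyloxypropan-2-yl)oxolan-2-yl]propyl]octa-2,6-dien-1-ol, via chloromagnesium alkoxide 23 (not isolated), via alkenylmagnesium chelate 24 (not isolated)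
Conditions: 22 (1.05 equiv), MeMgCl (1.05 equiv), THF, −20 °C; then 14 (1.0 equiv), CuI (15 mol %), −10 °C to rt; then 21 (1.5 equiv), NMP, further CuI (10 mol %), 0 °C to rt; aq NH4Cl
Reagents that add atoms: none
Why: Proposed new method: transmetalation of 14 gives an organocopper species (monovalent copper) whose alkoxide-directed addition across the triple bond of 23 puts C8 on C7, the alkyne carbon next to the CH2O group, and magnesium on C6 on the opposite face, because the alkoxide ties that magnesium into the five-membered oxamagnesacycle 24; copper-catalysed coupling of this alkenylmagnesium with the primary iodide 21 then forms C5–C6 with retention at the sp2 carbon. The closest known reactions are the CuI-catalysed anti carbomagnesiation of propargyl alcohol with capture by iodine, carbon dioxide or allyl halides, and the copper-catalysed coupling of alkenyl Grignard reagents with primary alkyl halides in THF/NMP; joining them in one flask with an unactivated sp3 iodide is the untested part. No ring of the target closes and no stereocentre is created; what is set is the C6=C7 geometry (6Z, with C5 cis to C18 and trans to C8). The step needs regioselectivity (carbon to C7) and anti addition, both secured by chelation of magnesium by the propargylic alkoxide, and retention in the alkylation, which is the normal course of copper-mediated sp2–sp3 coupling. The C18 hydroxyl is the only free one after work-up, so it is already distinguished from the silylated C1, C10 and C15 oxygens.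

Step 15
Reactants: 25 (2Z,6E)-8-(tert-butyldiphenylsilyloxy)-6-methyl-2-[(3S)-3-triethylsilyloxy-3-[(2R,5S)-2-methyl-5-(2-triethylsilyloxypropan-2-yl)oxolan-2-yl]propyl]octa-2,6-dien-1-ol
Product: 26 [(2Z,6E)-8-(tert-butyldiphenylsilyloxy)-6-methyl-2-[(3S)-3-triethylsilyloxy-3-[(2R,5S)-2-methyl-5-(2-triethylsilyloxypropan-2-yl)oxolan-2-yl]propyl]octa-2,6-dienyl] acetate
Conditions: Ac2O, pyridine, DMAP (cat.), CH2Cl2, 0 °C
Reagents that add atoms: acetic anhydride, CC(=O)OC(C)=O
Why: DMAP-catalysed acylation of the only free hydroxyl, the primary allylic C18–OH, under conditions that leave silyl ethers untouched.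

Step 16
Reactants: 26 [(2Z,6E)-8-(tert-butyldiphenylsilyloxy)-6-methyl-2-[(3S)-3-triethylsilyloxy-3-[(2R,5S)-2-methyl-5-(2-triethylsilyloxypropan-2-yl)oxolan-2-yl]propyl]octa-2,6-dienyl] acetate
Product: 27 [(2Z,6E)-8-hydroxy-2-[(3S)-3-hydroxy-3-[(2R,5S)-5-(2-hydroxypropan-2-yl)-2-methyloxolan-2-yl]propyl]-6-methylocta-2,6-dienyl] acetate (target)
Conditions: HF·pyridine (excess), pyridine, THF, 0 °C to rt
Reagents that add atoms: none
Why: Fluoride-driven desilylation with buffered HF·pyridine should cleave both triethylsilyl ethers quickly and the tert-butyldiphenylsilyl ether on longer exposure, while the acetate is inert to this mildly acidic, non-basic medium and has no nearby hydroxyl to migrate to.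

**Compound list**

1 | (R)-linalool, (3R)-3,7-dimethylocta-1,6-dien-3-ol | C=C[C@@](O)(C)CCC=C(C)C | starting material
2 | (3R)-5-[(2R)-3,3-dimethyloxiran-2-yl]-3-methylpent-1-en-3-ol | C=C[C@@](O)(C)CC[C@H]1OC1(C)C | intermediate
3 | 2-[(2S,5R)-5-ethenyl-5-methyloxolan-2-yl]propan-2-ol | C=C[C@@]1(C)CC[C@@H](C(C)(C)O)O1 | intermediate
4 | triethyl-[2-[(2S,5R)-5-ethenyl-5-methyloxolan-2-yl]propan-2-yloxy]silane | C=C[C@@]1(C)CC[C@@H](C(C)(C)O[Si](CC)(CC)CC)O1 | intermediate
5 | 3-[(2R,5S)-2-methyl-5-(2-triethylsilyloxypropan-2-yl)oxolan-2-yl]-1,2,4-trioxolane (epimers at the trioxolane carbon) | C1(OCOO1)[C@@]2(C)CC[C@@H](C(C)(C)O[Si](CC)(CC)CC)O2 | intermediate (not isolated)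
6 | (2R,5S)-2-methyl-5-(2-triethylsilyloxypropan-2-yl)oxolane-2-carbaldehyde | O=C[C@@]1(C)CC[C@@H](C(C)(C)O[Si](CC)(CC)CC)O1 | intermediate
7 | [(1S)-1-[(2R,5S)-2-methyl-5-(2-triethylsilyloxypropan-2-yl)oxolan-2-yl]but-3-enyl] diisopinocampheylborinate | C=CC[C@H](OB([C@@H]2C[C@@H]3C[C@@H](C3(C)C)[C@H]2C)[C@@H]2C[C@@H]3C[C@@H](C3(C)C)[C@H]2C)[C@@]1(C)CC[C@@H](C(C)(C)O[Si](CC)(CC)CC)O1 | intermediate (not isolated)
8 | (1S)-1-[(2R,5S)-2-methyl-5-(2-triethylsilyloxypropan-2-yl)oxolan-2-yl]but-3-en-1-ol | C=CC[C@H](O)[C@@]1(C)CC[C@@H](C(C)(C)O[Si](CC)(CC)CC)O1 | intermediate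
9 | triethyl-[(1S)-1-[(2R,5S)-2-methyl-5-(2-triethylsilyloxypropan-2-yl)oxolan-2-yl]but-3-enoxy]silane | C=CC[C@H](O[Si](CC)(CC)CC)[C@@]1(C)CC[C@@H](C(C)(C)O[Si](CC)(CC)CC)O1 | intermediate
10 | 3-[(2S)-2-triethylsilyloxy-2-[(2R,5S)-2-methyl-5-(2-triethylsilyloxypropan-2-yl)oxolan-2-yl]ethyl]-1,2,4-trioxolane (epimers at the trioxolane carbon) | C1(OCOO1)C[C@H](O[Si](CC)(CC)CC)[C@@]2(C)CC[C@@H](C(C)(C)O[Si](CC)(CC)CC)O2 | intermediate (not isolated)
11 | (3S)-3-triethylsilyloxy-3-[(2R,5S)-2-methyl-5-(2-triethylsilyloxypropan-2-yl)oxolan-2-yl]propanal | O=CC[C@H](O[Si](CC)(CC)CC)[C@@]1(C)CC[C@@H](C(C)(C)O[Si](CC)(CC)CC)O1 | intermediate (not isolated)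
12 | (3S)-3-triethylsilyloxy-3-[(2R,5S)-2-methyl-5-(2-triethylsilyloxypropan-2-yl)oxolan-2-yl]propan-1-ol | OCC[C@H](O[Si](CC)(CC)CC)[C@@]1(C)CC[C@@H](C(C)(C)O[Si](CC)(CC)CC)O1 | intermediate
13 | [(1S)-3-bromo-1-[(2R,5S)-2-methyl-5-(2-triethylsilyloxypropan-2-yl)oxolan-2-yl]propoxy]triethylsilane | BrCC[C@H](O[Si](CC)(CC)CC)[C@@]1(C)CC[C@@H](C(C)(C)O[Si](CC)(CC)CC)O1 | intermediate
14 | [(3S)-3-triethylsilyloxy-3-[(2R,5S)-2-methyl-5-(2-triethylsilyloxypropan-2-yl)oxolan-2-yl]propyl]magnesium bromide (fragment 2) | Br[Mg]CC[C@H](O[Si](CC)(CC)CC)[C@@]1(C)CC[C@@H](C(C)(C)O[Si](CC)(CC)CC)O1 | intermediate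
15 | tert-butyl(but-3-ynoxy)dimethylsilane | C#CCCO[Si](C)(C)C(C)(C)C | starting material
16 | [(1E)-4-(tert-butyldimethylsilyloxy)-2-methylbut-1-enyl]dimethylalane | C[Al](C)/C=C(C)/CCO[Si](C)(C)C(C)(C)C | intermediate (not isolated)
17 | lithium butyl[(1E)-4-(tert-butyldimethylsilyloxy)-2-methylbut-1-enyl]dimethylalanate | [Li+].CCCC[Al-](C)(C)/C=C(C)/CCO[Si](C)(C)C(C)(C)C | intermediate (not isolated)
18 | (2E)-5-(tert-butyldimethylsilyloxy)-3-methylpent-2-en-1-ol | OC/C=C(C)/CCO[Si](C)(C)C(C)(C)C | intermediate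
19 | tert-butyl-[(3E)-5-(tert-butyldiphenylsilyloxy)-3-methylpent-3-enoxy]dimethylsilane | CC(C)(C)[Si](C)(C)OCC/C(C)=C/CO[Si](c1ccccc1)(c1ccccc1)C(C)(C)C | intermediate
20 | (3E)-5-(tert-butyldiphenylsilyloxy)-3-methylpent-3-en-1-ol | OCC/C(C)=C/CO[Si](c1ccccc1)(c1ccccc1)C(C)(C)C | intermediate
21 | tert-butyl-[(2E)-5-iodo-3-methylpent-2-enoxy]diphenylsilane (fragment 3) | ICC/C(C)=C/CO[Si](c1ccccc1)(c1ccccc1)C(C)(C)C | intermediate
22 | prop-2-yn-1-ol | C#CCO | starting material
23 | chloromagnesium prop-2-yn-1-olate | C#CCO[Mg]Cl | intermediate (not isolated)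
24 | 4-[(3S)-3-triethylsilyloxy-3-[(2R,5S)-2-methyl-5-(2-triethylsilyloxypropan-2-yl)oxolan-2-yl]propyl]-2,5-dihydro-1,2-oxamagnesole (chelated C6-magnesio alkoxide) | [Mg]1OCC(CC[C@H](O[Si](CC)(CC)CC)[C@@]2(C)CC[C@@H](C(C)(C)O[Si](CC)(CC)CC)O2)=C1 | intermediate (not isolated)
25 | (2Z,6E)-8-(tert-butyldiphenylsilyloxy)-6-methyl-2-[(3S)-3-triethylsilyloxy-3-[(2R,5S)-2-methyl-5-(2-triethylsilyloxypropan-2-yl)oxolan-2-yl]propyl]octa-2,6-dien-1-ol | OC/C(=C\CC/C(C)=C/CO[Si](c1ccccc1)(c1ccccc1)C(C)(C)C)CC[C@H](O[Si](CC)(CC)CC)[C@@]1(C)CC[C@@H](C(C)(C)O[Si](CC)(CC)CC)O1 | intermediate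
26 | [(2Z,6E)-8-(tert-butyldiphenylsilyloxy)-6-methyl-2-[(3S)-3-triethylsilyloxy-3-[(2R,5S)-2-methyl-5-(2-triethylsilyloxypropan-2-yl)oxolan-2-yl]propyl]octa-2,6-dienyl] acetate | CC(=O)OC/C(=C\CC/C(C)=C/CO[Si](c1ccccc1)(c1ccccc1)C(C)(C)C)CC[C@H](O[Si](CC)(CC)CC)[C@@]1(C)CC[C@@H](C(C)(C)O[Si](CC)(CC)CC)O1 | intermediate
27 | [(2Z,6E)-8-hydroxy-2-[(3S)-3-hydroxy-3-[(2R,5S)-5-(2-hydroxypropan-2-yl)-2-methyloxolan-2-yl]propyl]-6-methylocta-2,6-dienyl] acetate | CC(=O)OC/C(=C\CC/C(C)=C/CO)CC[C@H](O)[C@@]1(C)CC[C@@H](C(C)(C)O)O1 | target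

**Step count**

Total step count: 16. Longest linear sequence: 12 steps (steps 1–9, 14, 15, 16).

**Steps most likely to fail**

1. Step 14 (the proposed new method). The alkenylmagnesium 24 may be protonated by the acetylenic C–H of alkoxide 23 that has not yet reacted. The sp2–sp3 alkylation may also be slower than dehydroiodination of the homoallylic iodide, or unreacted 14 may couple directly with 21. The fallback uses known chemistry, sets out from 14, 22 and 21 and comes back at 25. The carbomagnesiation is run as in step 14 as far as 24 and quenched with I2 (THF, −78 to 0 °C), which should give the (2Z)-iodoalkenol F1. Separately, 21 is converted by LiCl-mediated zinc insertion (Zn dust, LiCl, THF, 40 °C) into the alkylzinc iodide F2. Negishi coupling of F1 with excess F2 (Pd(OAc)2, SPhos, THF, rt; the free hydroxyl is tolerated by the zinc reagent) should form C5–C6 with retention of the alkene geometry and give 25.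

2. Step 5. Facial selectivity may be poor, or addition sluggish, at the aldehyde carbon next to the quaternary C11, leaving C10 epimers that are hard to separate. The fallback sets out from 6 and comes back at 12. An acetate aldol with the dianion of (S)-2-hydroxy-1,2,2-triphenylethyl acetate ((S)-HYTRA; LDA 2 equiv, THF, then MgBr2, −115 °C) should give the (3S)-β-hydroxy ester F3 under auxiliary control. Silylation (TESOTf, 2,6-lutidine, CH2Cl2, −78 °C) gives the silyl ether F4. LiAlH4 (Et2O, 0 °C) then reduces the ester to 12 with release of the triphenylethanediol, so steps 6 and 7 are skipped.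

3. Step 9. Magnesium insertion may be incomplete and accompanied by Wurtz-type homocoupling on small scale, giving a Grignard solution of uncertain titre for the key step. The fallback sets out from 12 and comes back at 14. Iodination (I2, PPh3, imidazole, CH2Cl2, 0 °C) gives the iodide F5, so step 8 is skipped. Iodine–lithium exchange (t-BuLi 2 equiv, Et2O/pentane, −78 °C) gives the alkyllithium F6, and immediate transmetalation with MgBr2·OEt2 at −78 °C gives 14. The cold ethereal medium should keep oxygen-to-carbon silyl migration in the lithium species slow.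

**Further compounds**

F1 | step 14 | (2Z,5S)-2-(iodomethylidene)-5-triethylsilyloxy-5-[(2R,5S)-2-methyl-5-(2-triethylsilyloxypropan-2-yl)oxolan-2-yl]pentan-1-ol | OC/C(=C\I)CC[C@H](O[Si](CC)(CC)CC)[C@@]1(C)CC[C@@H](C(C)(C)O[Si](CC)(CC)CC)O1
F2 | step 14 | [(3E)-5-(tert-butyldiphenylsilyloxy)-3-methylpent-3-enyl]zinc iodide | I[Zn]CC/C(C)=C/CO[Si](c1ccccc1)(c1ccccc1)C(C)(C)C
F3 | step 5 | [(1S)-2-hydroxy-1,2,2-triphenylethyl] (3S)-3-hydroxy-3-[(2R,5S)-2-methyl-5-(2-triethylsilyloxypropan-2-yl)oxolan-2-yl]propanoate | O=C(C[C@H](O)[C@@]1(C)CC[C@@H](C(C)(C)O[Si](CC)(CC)CC)O1)O[C@@H](c1ccccc1)C(O)(c1ccccc1)c1ccccc1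
F4 | step 5 | [(1S)-2-hydroxy-1,2,2-triphenylethyl] (3S)-3-triethylsilyloxy-3-[(2R,5S)-2-methyl-5-(2-triethylsilyloxypropan-2-yl)oxolan-2-yl]propanoate | O=C(C[C@H](O[Si](CC)(CC)CC)[C@@]1(C)CC[C@@H](C(C)(C)O[Si](CC)(CC)CC)O1)O[C@@H](c1ccccc1)C(O)(c1ccccc1)c1ccccc1
F5 | step 9 | [(1S)-3-iodo-1-[(2R,5S)-2-methyl-5-(2-triethylsilyloxypropan-2-yl)oxolan-2-yl]propoxy]triethylsilane | ICC[C@H](O[Si](CC)(CC)CC)[C@@]1(C)CC[C@@H](C(C)(C)O[Si](CC)(CC)CC)O1
F6 | step 9 | [(3S)-3-triethylsilyloxy-3-[(2R,5S)-2-methyl-5-(2-triethylsilyloxypropan-2-yl)oxolan-2-yl]propyl]lithium | [Li]CC[C@H](O[Si](CC)(CC)CC)[C@@]1(C)CC[C@@H](C(C)(C)O[Si](CC)(CC)CC)O1
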